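**Plan**
- Retrosynthesis first cuts the O3'–S bond (sulfation of the one free phenol) and the hydrogenolysable protecting groups, then the O1–C8a aryl ether of ring C, then the C2–C3 bond of the resulting 1,3-diketone, and last the C4–C4a and C3–C4 bonds of the ring A acetyl group.
- Forward, rings A and B come intact from 5-bromoresorcinol and methyl gallate. A crossed Claisen condensation joins them through C2–C3, and ring C is closed afterwards by copper-catalysed O-arylation.
- The enabling feature is that O1–C8a is an aryl–oxygen bond ortho to the C4 ketone on ring A. A C8a–Br bond and the enol oxygen at C2 of the C2–C3–C4 diketone are therefore placed to close the six-membered ring.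
- Protecting groups: benzyl on O5 and O7, diphenylmethylene on O4'/O5', allyl on O3', so that O3' alone can be freed and sulfated before one final hydrogenolysis.
- Stereochemistry: the target has no stereocentre. The only one on the route, the carbinol carbon of 6, is racemic and is removed by oxidation.

Key step: step 8

Assumption: the target is drawn as the free aryl hydrogen sulfate, so the sulfate is carried as its sodium salt and protonated only at the very end, in the cold, because aryl hydrogen sulfates hydrolyse in acid.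

**Step 1**
Reactants: 1 5-bromoresorcinol
Product: 2 1,3-bis(benzyloxy)-5-bromobenzene
Conditions: BnBr (2.2 equiv), K2CO3, DMF, 60 °C
Reagents that add atoms: benzyl bromide, BrCc1ccccc1
Why: Williamson ether synthesis on both phenoxides should proceed cleanly, the aryl bromide being inert to carbonate and benzyl bromide.

**Step 2**
Reactants: 2 1,3-bis(benzyloxy)-5-bromobenzene
Product: 4 2,4-bis(benzyloxy)-6-bromobenzaldehyde, via iminium chloride 3 (not isolated)
Conditions: POCl3, DMF, 0 → 75 °C; then H2O, rt
Reagents that add atoms: N,N-dimethylformamide, CN(C)C=O; water, O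
Why: Vilsmeier–Haack formylation of 3,5-dialkoxybromobenzenes is expected to go to the carbon next to bromine, which is para to one ether and ortho to the other, in preference to the more crowded carbon between the two ethers, and water hydrolyses the iminium salt 3 to the aldehyde.

**Step 3**
Reactants: 4 2,4-bis(benzyloxy)-6-bromobenzaldehyde
Product: 6 racemic 1-[2,4-bis(benzyloxy)-6-bromophenyl]ethanol, via bromomagnesium alkoxide 5 (not isolated)
Conditions: MeMgBr, THF, 0 °C; then H2O
Reagents that add atoms: methylmagnesium bromide, C[Mg]Br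
Why: Grignard addition to the aldehyde should outrun any bromine–magnesium exchange at 0 °C, and the new carbinol centre is formed without control (racemic) because the next step removes it.

**Step 4**
Reactants: 6 racemic 1-[2,4-bis(benzyloxy)-6-bromophenyl]ethanol
Product: 7 1-[2,4-bis(benzyloxy)-6-bromophenyl]ethanone
Conditions: Dess–Martin periodinane, CH2Cl2, rt
Reagents that add atoms: none
Why: Dess–Martin oxidation converts hindered secondary benzylic alcohols to aryl methyl ketones under near-neutral conditions that leave benzyl ethers and the aryl bromide alone.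

**Step 5**
Reactants: 8 methyl gallate
Product: 9 methyl 7-hydroxy-2,2-diphenyl-1,3-benzodioxole-5-carboxylate
Conditions: Ph2CCl2, Ph2O, 180 °C
Reagents that add atoms: dichlorodiphenylmethane, ClC(Cl)(c1ccccc1)c1ccccc1
Why: Ketalisation of a catechol with dichlorodiphenylmethane can only bridge two adjacent hydroxyls, and the symmetry of the triol makes both such pairs equivalent, so one benzodioxole with one free flanking phenol should result.

**Step 6**
Reactants: 9 methyl 7-hydroxy-2,2-diphenyl-1,3-benzodioxole-5-carboxylate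
Product: 10 methyl 7-(allyloxy)-2,2-diphenyl-1,3-benzodioxole-5-carboxylate
Conditions: allyl bromide, K2CO3, DMF, rt
Reagents that add atoms: allyl bromide, C=CCBr
Why: Williamson O-allylation of the remaining phenol installs a group that zerovalent palladium can later remove without touching benzyl ethers or the ketal.

**Step 7**
Reactants: 7 1-[2,4-bis(benzyloxy)-6-bromophenyl]ethanone, 10 methyl 7-(allyloxy)-2,2-diphenyl-1,3-benzodioxole-5-carboxylate
Product: 12 1-[2,4-bis(benzyloxy)-6-bromophenyl]-3-[7-(allyloxy)-2,2-diphenyl-1,3-benzodioxol-5-yl]propane-1,3-dione, via sodium enolate 11 (not isolated)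
Conditions: NaH, THF, reflux; then 1 M HCl, 0 °C
Reagents that add atoms: none
Why: In this crossed Claisen condensation the enolate of the doubly ortho-substituted ketone cannot easily self-condense, the ester has no α-hydrogen, and irreversible formation of the diketonate 11 pulls the equilibrium to the C2–C3 bond, acid work-up then giving 12.

**Step 8**
Reactants: 12 1-[2,4-bis(benzyloxy)-6-bromophenyl]-3-[7-(allyloxy)-2,2-diphenyl-1,3-benzodioxol-5-yl]propane-1,3-dione
Product: 14 5,7-bis(benzyloxy)-2-[7-(allyloxy)-2,2-diphenyl-1,3-benzodioxol-5-yl]-4H-chromen-4-one, via caesium enolate 13 (not isolated)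
Conditions: CuI (10 mol %), 1,10-phenanthroline (20 mol %), Cs2CO3 (2 equiv), dry DMF, 100 °C, Ar
Reagents that add atoms: none
Why: Cs2CO3 deprotonates C3 of 12 to the chelated Z-enolate 13, whose oxygen on the ring B side binds phenanthroline-ligated monovalent copper, the metal then inserts into the neighbouring C8a–Br bond to give a trivalent copper aryl enolate, and C–O reductive elimination forms O1–C8a and returns CuBr to the cycle. The closest known reaction is the Ullmann-type intramolecular O-arylation of 1-(2-haloaryl)-1,3-diketones, an established entry to flavones and chromones. Ring C, the six-membered pyranone, closes by attack of the enolate oxygen on the aromatic carbon C8a (formally 6-exo-trig at the carbon that loses bromide), the C2–C3–C4 unit and the C4–C4a bond holding both ends in one plane. No stereocentre is formed. The step needs O-arylation through the ring B-side oxygen, not C-arylation at C3 or attack by the ring A-side oxygen, and geometry secures this because either alternative would close a four-membered ring. Copper is used because the two benzyloxy groups donate into C4a and the doubly ortho-substituted ketone is twisted, so the carbonyl activates C8a too weakly for a reliable uncatalysed substitution, while dry DMF and a carbonate base hold back retro-Claisen cleavage and protodebromination.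

**Step 9**
Reactants: 14 5,7-bis(benzyloxy)-2-[7-(allyloxy)-2,2-diphenyl-1,3-benzodioxol-5-yl]-4H-chromen-4-one
Product: 15 5,7-bis(benzyloxy)-2-(7-hydroxy-2,2-diphenyl-1,3-benzodioxol-5-yl)-4H-chromen-4-one
Conditions: Pd(PPh3)4 (5 mol %), morpholine, THF, rt
Reagents that add atoms: none
Why: In this Tsuji–Trost deallylation zerovalent palladium ionises the allyl aryl ether to a π-allyl complex that morpholine captures, which should free O3' alone since benzyl ethers, the ketal and the flavone core do not react.

**Step 10**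
Reactants: 15 5,7-bis(benzyloxy)-2-(7-hydroxy-2,2-diphenyl-1,3-benzodioxol-5-yl)-4H-chromen-4-one
Product: 17 sodium 5-[5,7-bis(benzyloxy)-4-oxo-4H-chromen-2-yl]-2,2-diphenyl-1,3-benzodioxol-7-yl sulfate, via pyridinium sulfate 16 (not isolated)
Conditions: SO3·pyridine, pyridine, 50 °C; then aq. NaHCO3
Reagents that add atoms: sulfur trioxide–pyridine complex, O=S(=O)=O.c1ccncc1; sodium hydrogen carbonate, [Na+].OC([O-])=O
Why: O-sulfation of a phenol with the sulfur trioxide–pyridine complex can only occur at the single free hydroxyl, and exchange to the sodium salt removes the pyridine that would otherwise inhibit the hydrogenolysis catalyst.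

**Step 11**
Reactants: 17 sodium 5-[5,7-bis(benzyloxy)-4-oxo-4H-chromen-2-yl]-2,2-diphenyl-1,3-benzodioxol-7-yl sulfate
Product: 19 tricetin 3'-sulfate, via sodium tricetin 3'-sulfate 18 (not isolated)
Conditions: H2 (1 atm), Pd(OH)2/C, THF/MeOH/H2O, rt; then HCl (1.0 equiv), 0 °C, C18 desalting, lyophilisation
Reagents that add atoms: none
Why: Catalytic hydrogenolysis cleaves the benzylic C–O bonds of both benzyl ethers and of the diphenylmethylene ketal while the aryl sulfate anion is inert to hydrogen over palladium, and one equivalent of cold acid then gives the free hydrogen sulfate.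

**Compound list**
1 | 5-bromoresorcinol | Oc1cc(O)cc(Br)c1 | starting material
2 | 1,3-bis(benzyloxy)-5-bromobenzene | Brc1cc(OCc2ccccc2)cc(OCc2ccccc2)c1 | intermediate
3 | N-{[2,4-bis(benzyloxy)-6-bromophenyl]methylidene}-N-methylmethanaminium chloride | C[N+](C)=Cc1c(Br)cc(OCc2ccccc2)cc1OCc1ccccc1.[Cl-] | intermediate (not isolated)
4 | 2,4-bis(benzyloxy)-6-bromobenzaldehyde | O=Cc1c(Br)cc(OCc2ccccc2)cc1OCc1ccccc1 | intermediate
5 | bromomagnesium 1-[2,4-bis(benzyloxy)-6-bromophenyl]ethoxide, racemic | CC(O[Mg]Br)c1c(Br)cc(OCc2ccccc2)cc1OCc1ccccc1 | intermediate (not isolated)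
6 | 1-[2,4-bis(benzyloxy)-6-bromophenyl]ethanol, racemic | CC(O)c1c(Br)cc(OCc2ccccc2)cc1OCc1ccccc1 | intermediate
7 | 1-[2,4-bis(benzyloxy)-6-bromophenyl]ethanone | CC(=O)c1c(Br)cc(OCc2ccccc2)cc1OCc1ccccc1 | intermediate
8 | methyl gallate | COC(=O)c1cc(O)c(O)c(O)c1 | starting material
9 | methyl 7-hydroxy-2,2-diphenyl-1,3-benzodioxole-5-carboxylate | COC(=O)c1cc(O)c2OC(c3ccccc3)(c3ccccc3)Oc2c1 | intermediate
10 | methyl 7-(allyloxy)-2,2-diphenyl-1,3-benzodioxole-5-carboxylate | COC(=O)c1cc(OCC=C)c2OC(c3ccccc3)(c3ccccc3)Oc2c1 | intermediate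
11 | sodium Z-enolate of diketone 12 | [Na+].[O-]/C(=C\C(=O)c1cc(OCC=C)c2OC(c3ccccc3)(c3ccccc3)Oc2c1)c1c(Br)cc(OCc2ccccc2)cc1OCc1ccccc1 | intermediate (not isolated)
12 | 1-[2,4-bis(benzyloxy)-6-bromophenyl]-3-[7-(allyloxy)-2,2-diphenyl-1,3-benzodioxol-5-yl]propane-1,3-dione | O=C(CC(=O)c1cc(OCC=C)c2OC(c3ccccc3)(c3ccccc3)Oc2c1)c1c(Br)cc(OCc2ccccc2)cc1OCc1ccccc1 | intermediate
13 | caesium Z-enolate of diketone 12, enolate oxygen on the ring B side | [Cs+].[O-]/C(=C\C(=O)c1c(Br)cc(OCc2ccccc2)cc1OCc1ccccc1)c1cc(OCC=C)c2OC(c3ccccc3)(c3ccccc3)Oc2c1 | intermediate (not isolated)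
14 | 5,7-bis(benzyloxy)-2-[7-(allyloxy)-2,2-diphenyl-1,3-benzodioxol-5-yl]-4H-chromen-4-one | O=c1cc(-c2cc(OCC=C)c3OC(c4ccccc4)(c4ccccc4)Oc3c2)oc2cc(OCc3ccccc3)cc(OCc3ccccc3)c12 | intermediate
15 | 5,7-bis(benzyloxy)-2-(7-hydroxy-2,2-diphenyl-1,3-benzodioxol-5-yl)-4H-chromen-4-one | O=c1cc(-c2cc(O)c3OC(c4ccccc4)(c4ccccc4)Oc3c2)oc2cc(OCc3ccccc3)cc(OCc3ccccc3)c12 | intermediate
16 | pyridinium 5-[5,7-bis(benzyloxy)-4-oxo-4H-chromen-2-yl]-2,2-diphenyl-1,3-benzodioxol-7-yl sulfate | O=c1cc(-c2cc(OS(=O)(=O)[O-])c3OC(c4ccccc4)(c4ccccc4)Oc3c2)oc2cc(OCc3ccccc3)cc(OCc3ccccc3)c12.c1cc[nH+]cc1 | intermediate (not isolated)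
17 | sodium 5-[5,7-bis(benzyloxy)-4-oxo-4H-chromen-2-yl]-2,2-diphenyl-1,3-benzodioxol-7-yl sulfate | O=c1cc(-c2cc(OS(=O)(=O)[O-])c3OC(c4ccccc4)(c4ccccc4)Oc3c2)oc2cc(OCc3ccccc3)cc(OCc3ccccc3)c12.[Na+] | intermediate
18 | sodium tricetin 3'-sulfate | O=c1cc(-c2cc(O)c(O)c(OS(=O)(=O)[O-])c2)oc2cc(O)cc(O)c12.[Na+] | intermediate (not isolated)
19 | tricetin 3'-sulfate | O=c1cc(-c2cc(O)c(O)c(OS(=O)(=O)O)c2)oc2cc(O)cc(O)c12 | target

**Total step count:** 11

**Longest linear sequence:** 9 steps (steps 1–4 and 7–11, from 5-bromoresorcinol); the ring B branch is steps 5–6.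

**Steps most likely to fail**

Step 8. Hydrodebromination at C8a and base-induced retro-Claisen cleavage of the diketone may outpace copper insertion into the hindered, electron-rich C–Br bond. The fallback closes ring C from the other side by known chemistry, setting out from ester 10 and coming back at flavone 14. Commercial 2,4,6-trihydroxyacetophenone is benzylated at O4 and O6 (BnBr, K2CO3, DMF; the hydrogen-bonded 2-hydroxyl stays free) to 1-[2,4-bis(benzyloxy)-6-hydroxyphenyl]ethanone F1. Its dianion (NaH, THF, reflux) is C-acylated by 10 to 1-[2,4-bis(benzyloxy)-6-hydroxyphenyl]-3-[7-(allyloxy)-2,2-diphenyl-1,3-benzodioxol-5-yl]propane-1,3-dione F2. Catalytic p-TsOH in toluene at 80 °C then dehydrates F2 to 14 through O1–C2 bond formation.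

Step 7. Acyl transfer from the electron-rich, poorly electrophilic ester to the enolate may stall, so that proton exchange and slow enolate decomposition dominate at reflux. The fallback raises the acyl donor to an acid chloride, setting out from ester 10 and coming back at diketone 12. LiOH in THF/MeOH/H2O gives 7-(allyloxy)-2,2-diphenyl-1,3-benzodioxole-5-carboxylic acid F3. (COCl)2 with catalytic DMF in CH2Cl2 gives 7-(allyloxy)-2,2-diphenyl-1,3-benzodioxole-5-carbonyl chloride F4. The lithium enolate of ketone 7 (LiN(SiMe3)2, 2.2 equiv, THF, −78 °C) is C-acylated by F4, the second equivalent of base holding the product as its enolate, and acidic work-up returns 12.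

Step 11. Hydrogenation may saturate the C2–C3 double bond or stall at the diphenylmethylene ketal, and the sulfate may be lost by acid-catalysed hydrolysis while the free acid is released. The fallback carries the sulfate as a neutral, acid-stable diester and avoids hydrogen, setting out from phenol 15 and coming back at 19. 2,2,2-Trichloroethyl chlorosulfate, Et3N and DMAP in THF give 5,7-bis(benzyloxy)-2-(2,2-diphenyl-7-{[(2,2,2-trichloroethoxy)sulfonyl]oxy}-1,3-benzodioxol-5-yl)-4H-chromen-4-one F5. BCl3 with pentamethylbenzene in CH2Cl2 at −78 °C, followed by aqueous work-up, removes both benzyl ethers and the ketal to give tricetin 3'-(2,2,2-trichloroethyl sulfate) F6. Zinc dust and HCO2NH4 in MeOH unmask the sulfate by reductive elimination of the trichloroethyl group, giving ammonium tricetin 3'-sulfate F7, and one equivalent of cold HCl gives 19.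

**Further compounds**
F1 | step 8 | 1-[2,4-bis(benzyloxy)-6-hydroxyphenyl]ethanone | CC(=O)c1c(O)cc(OCc2ccccc2)cc1OCc1ccccc1
F2 | step 8 | 1-[2,4-bis(benzyloxy)-6-hydroxyphenyl]-3-[7-(allyloxy)-2,2-diphenyl-1,3-benzodioxol-5-yl]propane-1,3-dione | O=C(CC(=O)c1cc(OCC=C)c2OC(c3ccccc3)(c3ccccc3)Oc2c1)c1c(O)cc(OCc2ccccc2)cc1OCc1ccccc1
F3 | step 7 | 7-(allyloxy)-2,2-diphenyl-1,3-benzodioxole-5-carboxylic acid | OC(=O)c1cc(OCC=C)c2OC(c3ccccc3)(c3ccccc3)Oc2c1
F4 | step 7 | 7-(allyloxy)-2,2-diphenyl-1,3-benzodioxole-5-carbonyl chloride | ClC(=O)c1cc(OCC=C)c2OC(c3ccccc3)(c3ccccc3)Oc2c1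
F5 | step 11 | 5,7-bis(benzyloxy)-2-(2,2-diphenyl-7-{[(2,2,2-trichloroethoxy)sulfonyl]oxy}-1,3-benzodioxol-5-yl)-4H-chromen-4-one | O=c1cc(-c2cc(OS(=O)(=O)OCC(Cl)(Cl)Cl)c3OC(c4ccccc4)(c4ccccc4)Oc3c2)oc2cc(OCc3ccccc3)cc(OCc3ccccc3)c12
F6 | step 11 | tricetin 3'-(2,2,2-trichloroethyl sulfate) | O=c1cc(-c2cc(O)c(O)c(OS(=O)(=O)OCC(Cl)(Cl)Cl)c2)oc2cc(O)cc(O)c12
F7 | step 11 | ammonium tricetin 3'-sulfate | O=c1cc(-c2cc(O)c(O)c(OS(=O)(=O)[O-])c2)oc2cc(O)cc(O)c12.[NH4+]
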